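**Plan**
1. Skeleton numbering used below: ring B (pyrrolidine) N-4, C-1, C-2, C-3, C-9a; ring A (azepane) N-4, C-5 to C-9, C-9a; ring C (cyclohexane) C-1, C-9a, C-9, C-10, C-11, C-12; ring D (fused lactone) C-11 to C-14 and O; ring E (pendant lactone on C-3) C-18 to C-21 and O; ethyl C-16/C-17 on C-10.
2. Cuts, in retrosynthetic order: N–O; C-16=C-17 (ethyl from vinyl); C-10–C-11 (ring C); C-10=C-16 (Wittig); N-4–C-5 (ring A); C-9–C-9a (Mannich); C-18–C-19 and the ring E C–O bond; C-1–C-12 (conjugate addition).
3. Enabling feature: C-11 is a ring C atom and also the O-bearing carbon of lactone ring D. As the acetal carbon of a 5-alkoxybutanolide it is a latent acyl-oxocarbenium ion, and its ring C neighbour C-10 carries the ethyl group, which can be masked as the vinyl end of an allylsilane.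
4. Forward order: ring B from 4-oxo-L-proline; ring D (menthyl acetal butenolide) joined at C-1; ring E by ketone reduction and lactonisation; ring A by reductive amination; ring C last by cationic closure of C-10 onto C-11; then vinyl hydrogenation and N-oxidation.
5. Stereochemistry: C-3 from L-proline; C-20 from the (R)-bromo ester; C-12 and C-13 from the menthyl acetal; C-1 by hydrogenation anti to the C-3 ester; C-18 by Felkin–Anh reduction; C-9a by trans addition to the N-acyliminium ion; C-9 from the oxazolidinone auxiliary; C-10 and C-11 in the key step; the N-oxide by attack on the open face.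
6. Helpers: the menthyloxy group (stereocontrol, then leaving group), SiMe3 and the vinyl group leave in steps 18 and 19; Boc, benzyl and the auxiliary leave earlier.

Key step: step 18

Assumption: the C-5 epimers of menthyl acetal 7 are separable by crystallisation and interconvert under acid, as is usual for 5-alkoxyfuranones, so the (5S) epimer can be used alone.

Step 1
Reactants: 1 N-Boc-4-oxo-L-proline benzyl ester
Product: 2 enol triflate (C-1=C-2 alkene)
Conditions: NaN(SiMe3)2, PhNTf2, THF, −78 °C
Reagents that add atoms: N-phenylbis(trifluoromethanesulfonimide), O=S(=O)(N(c1ccccc1)S(=O)(=O)C(F)(F)F)C(F)(F)F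
Why: Kinetic enolisation of the ketone and O-sulfonylation (enol triflate formation) is standard for 4-oxoprolinates and should leave C-3 untouched at −78 °C, a minor C-1=C-9a regioisomer converging on the same compound in step 6.

Step 2
Reactants: 2 enol triflate
Product: 3 alkenyl pinacol boronate
Conditions: B2pin2, PdCl2(dppf) (cat.), KOAc, 1,4-dioxane, 80 °C
Reagents that add atoms: bis(pinacolato)diboron, CC1(C)OB(OC1(C)C)B1OC(C)(C)C(C)(C)O1
Why: Miyaura borylation of an alkenyl triflate with the weak base KOAc should not epimerise the allylic C-3 centre.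

Step 3
Reactants: 4 3-methylfuran-2(5H)-one
Product: 5 5-bromo-3-methylfuran-2(5H)-one (racemic)
Conditions: NBS, AIBN (cat.), PhCF3, 85 °C
Reagents that add atoms: N-bromosuccinimide, O=C1CCC(=O)N1Br
Why: Wohl–Ziegler bromination at the γ-carbon, which is allylic and α to the ring oxygen, is the standard entry to this bromobutenolide.

Step 4
Reactants: 5 bromobutenolide; 6 (+)-menthol
Product: 7 (5S)-menthyl acetal butenolide
Conditions: Ag2CO3, CH2Cl2, rt; crystallisation of the (5S) epimer, mother liquor re-equilibrated with TsOH (cat.)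
Reagents that add atoms: none
Why: Silver-assisted substitution of the pseudo-acid bromide by the alcohol (acetal formation through the furanonyl cation) gives both C-5 epimers, of which the (5S) one is taken on as stereocontrol element for C-12 and later as leaving group of the key step.

Step 5
Reactants: 3 alkenyl boronate; 7 menthyl acetal butenolide
Product: 8 alkenyl butanolide
Conditions: [Rh(cod)OH]2 (cat.), Et3N, 1,4-dioxane/H2O 10:1, 40 °C
Reagents that add atoms: none
Why: Rh-catalysed conjugate addition of the alkenylboronate (Hayashi–Miyaura reaction) should deliver the alkenyl group to C-12 anti to the menthyloxy group, and kinetic protonation of the rhodium enolate at C-13 anti to the new bulky substituent should leave the methyl group cis to it.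

Step 6
Reactants: 8 alkenyl butanolide
Product: 9 pyrrolidine acid
Conditions: H2 (1 atm), Pd/C, EtOAc, rt
Reagents that add atoms: none
Why: Heterogeneous hydrogenation should add hydrogen to the pyrroline alkene from the face opposite the C-3 ester, which sets C-1 with the lactone cis to the carboxyl group, and the same catalyst hydrogenolyses the benzyl ester.

Step 7
Reactants: 9 pyrrolidine acid
Product: 10 S-ethyl thioester
Conditions: EtSH, EDC·HCl, DMAP (cat.), CH2Cl2, 0 °C to rt
Reagents that add atoms: ethanethiol, CCS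
Why: Carbodiimide-mediated thioesterification of a urethane-protected amino acid should proceed without epimerisation at C-3 and prepares the acyl group for ketone synthesis.

Step 8
Reactants: 10 S-ethyl thioester; 11 methyl (2R)-3-bromo-2-methylpropanoate
Product: 13 C-18 ketone, via organozinc bromide 12 (not isolated)
Conditions: 11, Zn dust, LiCl, THF, 50 °C; then 10, PdCl2(PPh3)2 (cat.), toluene/THF, rt
Reagents that add atoms: none
Why: Fukuyama coupling of the thioester with the zinc homoenolate, formed by zinc insertion without touching its β-stereocentre, should give the ketone without over-addition and tolerates lactone, acetal and carbamate.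

Step 9
Reactants: 13 C-18 ketone
Product: 15 bis-lactone carbamate, via hydroxy ester 14 (not isolated)
Conditions: LiBH(s-Bu)3, THF, −78 to 0 °C; aq. NH4Cl; then PPTS (cat.), CH2Cl2, rt
Reagents that add atoms: none
Why: Felkin–Anh reduction of the α-(N-Boc-amino) ketone by the bulky hydride, anti to the C-3–N bond, should give the threo (18S) alcohol, which lactonises onto the methyl ester to close ring E.

Step 10
Reactants: 15 bis-lactone carbamate
Product: 16 C-9a methoxy carbamate (both C-9a epimers)
Conditions: graphite anode, Pt cathode, Et4NOTs, MeOH, 0 °C, constant current (about 2.5 F/mol)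
Reagents that add atoms: methanol, CO
Why: Shono oxidation (anodic α-methoxylation of a carbamate) should occur at the unsubstituted C-9a methylene and not at the hindered C-3 methine, which is also deactivated by the neighbouring acyloxy group.

Step 11
Reactants: 17 (4R)-4-benzyloxazolidin-2-one; 18 hept-6-enoyl chloride
Product: 19 N-(hept-6-enoyl)oxazolidinone
Conditions: n-BuLi, THF, −78 °C; then 18
Reagents that add atoms: none
Why: N-acylation of the lithiated oxazolidinone by the acid chloride is the standard preparation of such imides.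

Step 12
Reactants: 16 C-9a methoxy carbamate; 19 N-(hept-6-enoyl)oxazolidinone
Product: 22 Mannich adduct, via titanium enolate 20 (not isolated), via N-acyliminium ion 21 (not isolated)
Conditions: 19, TiCl4, iPr2NEt, CH2Cl2, −78 °C; then 16, −78 to −20 °C
Reagents that add atoms: none
Why: In this Mannich-type addition the N-acyliminium carbon C-9a should be attacked trans to the lactone on C-1 (and to the one on C-3), and the chelated Z chlorotitanium enolate should react on the face opposite the benzyl group of the (R)-auxiliary, which sets C-9.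

Step 13
Reactants: 22 Mannich adduct
Product: 23 C-5 aldehyde
Conditions: O3, CH2Cl2/MeOH, −78 °C; then PPh3
Reagents that add atoms: ozone, [O-][O+]=O
Why: Ozonolysis with reductive work-up cleaves the only C=C bond to the C-5 aldehyde.

Step 14
Reactants: 23 C-5 aldehyde
Product: 25 ring A amine, via cyclic iminium ion 24 (not isolated)
Conditions: CF3CO2H, CH2Cl2, 0 °C; evaporation; then NaBH(OAc)3, ClCH2CH2Cl, rt
Reagents that add atoms: none
Why: Removal of the Boc group lets the ammonium ion condense with the C-5 aldehyde to a seven-membered cyclic iminium ion, whose reduction (intramolecular reductive amination) closes ring A without freeing a secondary amine that could attack the lactones.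

Step 15
Reactants: 25 ring A amine
Product: 26 C-10 aldehyde
Conditions: Cp2Zr(H)Cl, THF, rt; then H2O
Reagents that add atoms: none
Why: Hydrozirconation of the imide carbonyl and hydrolysis of the zirconated hemiaminal (amide-to-aldehyde reduction with Cp2Zr(H)Cl) should release the aldehyde and the auxiliary while esters and lactones are not reduced.

Step 16
Reactants: 27 methyltriphenylphosphonium bromide; 28 (iodomethyl)trimethylsilane
Product: 30 silylethylphosphonium iodide, via methylenetriphenylphosphorane 29 (not isolated)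
Conditions: n-BuLi, THF, 0 °C; then 28, rt
Reagents that add atoms: none
Why: C-alkylation of methylenetriphenylphosphorane with the iodomethylsilane is the usual route to this β-silylethylphosphonium salt.

Step 17
Reactants: 26 C-10 aldehyde; 30 silylethylphosphonium iodide
Product: 32 Z-allylsilane, via silyl ylide 31 (not isolated)
Conditions: 30, KN(SiMe3)2, THF, −78 °C; then 26, −78 to 0 °C
Reagents that add atoms: none
Why: Wittig olefination with a non-stabilised ylide under salt-free conditions should give the Z-allylsilane, and the fast reaction at low temperature should outrun epimerisation at C-9 and β-elimination of the amine.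

Step 18
Reactants: 32 Z-allylsilane
Product: 34 vinyl pentacycle, via acyl-oxocarbenium ion 33 (not isolated)
Conditions: Me3SiOTf, 2,6-di-tert-butylpyridine, CH2Cl2, −78 to −30 °C; aq. NaHCO3
Reagents that add atoms: none
Why: Me3SiOTf ionises the only O,O-acetal, and loss of the menthyloxy group from C-11 gives the cyclic acyl-oxocarbenium ion 33, which is attacked at C-11 by the γ-carbon (C-10) of the Z-allylsilane with loss of the silyl group (β-silicon effect), an intramolecular Hosomi–Sakurai reaction whose closest known relative is the C-allylation of 5-alkoxybutanolides by allylsilanes. Ring C closes by one C–C bond in a 6-exo mode with respect to both the C=O+ bond and the alkene. C-11 is controlled by the tether, because the nucleophile hangs on C-12 through C-1, C-9a and C-9 and can reach only the face of the planar cation that bears the C-12–C-1 bond, which gives the cis-fused lactone. C-10 is controlled by A(1,3) strain, because the Z-alkene holds H-9 in its plane, so that the cation, arriving from the C-9a side, adds to the alkene face opposite C-8 and the vinyl group should end up trans to C-8 and trans to the lactone oxygen. The step needs chemoselective ionisation, γ-regioselectivity and facial selectivity at C-10, and these are secured by the single acetal (N-4 being tied up as its silylammonium ion), by the silicon, and by the Z geometry from step 17 together with the trans ring B/ring C junction already fixed at C-1 and C-9a.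

Step 19
Reactants: 34 vinyl pentacycle
Product: 35 tertiary amine (N-deoxy target)
Conditions: H2 (1 atm), Pd/C, EtOAc, rt
Reagents that add atoms: none
Why: Catalytic hydrogenation of the monosubstituted alkene turns the vinyl helper into the ethyl group without affecting the lactones or the amine.

Step 20
Reactants: 35 tertiary amine
Product: 36 target
Conditions: mCPBA, CH2Cl2, 0 °C
Reagents that add atoms: 3-chloroperoxybenzoic acid, OOC(=O)c1cccc(Cl)c1
Why: N-oxidation of the tertiary amine by the peracid should occur on the lone pair of the invertomer with trans-fused rings A and B, from the face of ring B opposite the pendant lactone on C-3 and the lactone-bearing substituent on C-1, which gives the N-oxide configuration of the target.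

**Compound list** (Men = (1S,2R,5S)-menthyl)

1 | 2-benzyl 1-tert-butyl (2S)-4-oxopyrrolidine-1,2-dicarboxylate | CC(C)(C)OC(=O)N1CC(=O)C[C@H]1C(=O)OCc1ccccc1 | starting material
2 | 2-benzyl 1-tert-butyl (2S)-4-[(trifluoromethylsulfonyl)oxy]-2,5-dihydro-1H-pyrrole-1,2-dicarboxylate | CC(C)(C)OC(=O)N1CC(OS(=O)(=O)C(F)(F)F)=C[C@H]1C(=O)OCc1ccccc1 | intermediate
3 | 2-benzyl 1-tert-butyl (2S)-4-(4,4,5,5-tetramethyl-1,3,2-dioxaborolan-2-yl)-2,5-dihydro-1H-pyrrole-1,2-dicarboxylate | CC(C)(C)OC(=O)N1CC(B2OC(C)(C)C(C)(C)O2)=C[C@H]1C(=O)OCc1ccccc1 | intermediate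
4 | 3-methylfuran-2(5H)-one | CC1=CCOC1=O | starting material
5 | 5-bromo-3-methylfuran-2(5H)-one (racemic) | CC1=CC(Br)OC1=O | intermediate
6 | (+)-menthol, (1S,2R,5S)-5-methyl-2-(propan-2-yl)cyclohexan-1-ol | CC(C)[C@H]1CC[C@H](C)C[C@@H]1O | starting material
7 | (5S)-3-methyl-5-(Men-oxy)furan-2(5H)-one | CC1=C[C@@H](O[C@H]2C[C@@H](C)CC[C@@H]2C(C)C)OC1=O | intermediate
8 | 2-benzyl 1-tert-butyl (2S)-4-[4-methyl-2-(Men-oxy)-5-oxooxolan-3-yl]-2,5-dihydro-1H-pyrrole-1,2-dicarboxylate; on the lactone the pyrroline (at C-12) is trans to the Men-oxy group (C-11) and cis to the methyl (C-13) | CC(C)(C)OC(=O)N1CC([C@H]2[C@@H](C)C(=O)O[C@@H]2O[C@H]3C[C@@H](C)CC[C@@H]3C(C)C)=C[C@H]1C(=O)OCc1ccccc1 | intermediate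
9 | (2S,4R)-1-Boc-4-[lactone as in 8]pyrrolidine-2-carboxylic acid; lactone on C-1 cis to the carboxyl on C-3 | CC(C)(C)OC(=O)N1C[C@@H]([C@H]2[C@@H](C)C(=O)O[C@@H]2O[C@H]3C[C@@H](C)CC[C@@H]3C(C)C)C[C@H]1C(=O)O | intermediate
10 | S-ethyl thioester of 9 | CC(C)(C)OC(=O)N1C[C@@H]([C@H]2[C@@H](C)C(=O)O[C@@H]2O[C@H]3C[C@@H](C)CC[C@@H]3C(C)C)C[C@H]1C(=O)SCC | intermediate
11 | methyl (2R)-3-bromo-2-methylpropanoate | COC(=O)[C@@H](C)CBr | starting material
12 | bromo[(2R)-3-methoxy-2-methyl-3-oxopropyl]zinc | COC(=O)[C@@H](C)C[Zn]Br | intermediate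
13 | C-18 ketone: Boc-pyrrolidine with the ring D lactone on C-1 and a (3S)-4-methoxy-3-methyl-4-oxobutanoyl group on C-3 | CC(C)(C)OC(=O)N1C[C@@H]([C@H]2[C@@H](C)C(=O)O[C@@H]2O[C@H]3C[C@@H](C)CC[C@@H]3C(C)C)C[C@H]1C(=O)C[C@H](C)C(=O)OC | intermediate
14 | (18S)-hydroxy ester from 13 (threo to C-3) | CC(C)(C)OC(=O)N1C[C@@H]([C@H]2[C@@H](C)C(=O)O[C@@H]2O[C@H]3C[C@@H](C)CC[C@@H]3C(C)C)C[C@H]1[C@@H](O)C[C@H](C)C(=O)OC | intermediate
15 | bis-lactone carbamate: Boc-pyrrolidine with ring D (Men acetal) on C-1 and ring E ((18S,20S)-4-methyl-5-oxooxolan-2-yl) on C-3, the two cis | CC(C)(C)OC(=O)N1C[C@@H]([C@H]2[C@@H](C)C(=O)O[C@@H]2O[C@H]3C[C@@H](C)CC[C@@H]3C(C)C)C[C@H]1[C@@H]1C[C@H](C)C(=O)O1 | intermediate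
16 | 15 with methoxy at C-9a (both epimers) | CC(C)(C)OC(=O)N1C(OC)[C@@H]([C@H]2[C@@H](C)C(=O)O[C@@H]2O[C@H]3C[C@@H](C)CC[C@@H]3C(C)C)C[C@H]1[C@@H]1C[C@H](C)C(=O)O1 | intermediate
17 | (4R)-4-benzyl-1,3-oxazolidin-2-one | O=C1N[C@H](Cc2ccccc2)CO1 | starting material
18 | hept-6-enoyl chloride | C=CCCCCC(=O)Cl | starting material
19 | (4R)-4-benzyl-3-(hept-6-enoyl)-1,3-oxazolidin-2-one | C=CCCCCC(=O)N1[C@H](Cc2ccccc2)COC1=O | intermediate
20 | Z trichlorotitanium enolate of 19 | C=CCCC/C=C(\O[Ti](Cl)(Cl)Cl)N1[C@H](Cc2ccccc2)COC1=O | intermediate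
21 | N-Boc N-acyliminium ion (N-4=C-9a) from 16 | CC(C)(C)OC(=O)[N+]1=C[C@@H]([C@H]2[C@@H](C)C(=O)O[C@@H]2O[C@H]3C[C@@H](C)CC[C@@H]3C(C)C)C[C@H]1[C@@H]1C[C@H](C)C(=O)O1 | intermediate
22 | Mannich adduct: 15 carrying at C-9a (trans to the C-1 lactone) the C-9 carbon, which bears a pent-4-enyl chain and the acyloxazolidinone | CC(C)(C)OC(=O)N1[C@H]([C@H](CCCC=C)C(=O)N2[C@H](Cc3ccccc3)COC2=O)[C@@H]([C@H]2[C@@H](C)C(=O)O[C@@H]2O[C@H]3C[C@@H](C)CC[C@@H]3C(C)C)C[C@H]1[C@@H]1C[C@H](C)C(=O)O1 | intermediate
23 | C-5 aldehyde (22 with 4-oxobutyl in place of pent-4-enyl) | CC(C)(C)OC(=O)N1[C@H]([C@H](CCCC=O)C(=O)N2[C@H](Cc3ccccc3)COC2=O)[C@@H]([C@H]2[C@@H](C)C(=O)O[C@@H]2O[C@H]3C[C@@H](C)CC[C@@H]3C(C)C)C[C@H]1[C@@H]1C[C@H](C)C(=O)O1 | intermediate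
24 | bicyclic iminium ion (N-4=C-5) | O=C(N1[C@H](Cc2ccccc2)COC1=O)[C@H]1CCCC=[N+]2[C@H]1[C@H](C[C@H]2[C@@H]3C[C@H](C)C(=O)O3)[C@H]4[C@@H](C)C(=O)O[C@@H]4O[C@H]5C[C@@H](C)CC[C@@H]5C(C)C | intermediate
25 | pyrrolo[1,2-a]azepane (rings A and B) with the acyloxazolidinone on C-9, ring D (Men acetal) on C-1 and ring E on C-3 | O=C(N1[C@H](Cc2ccccc2)COC1=O)[C@H]1CCCCN2[C@H]1[C@H](C[C@H]2[C@@H]3C[C@H](C)C(=O)O3)[C@H]4[C@@H](C)C(=O)O[C@@H]4O[C@H]5C[C@@H](C)CC[C@@H]5C(C)C | intermediate
26 | C-10 aldehyde (25 with CHO on C-9) | O=C[C@H]1CCCCN2[C@H]1[C@H](C[C@H]2[C@@H]3C[C@H](C)C(=O)O3)[C@H]4[C@@H](C)C(=O)O[C@@H]4O[C@H]5C[C@@H](C)CC[C@@H]5C(C)C | intermediate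
27 | methyltriphenylphosphonium bromide | C[P+](c1ccccc1)(c1ccccc1)c1ccccc1.[Br-] | starting material
28 | (iodomethyl)trimethylsilane | C[Si](C)(C)CI | starting material
29 | methylenetriphenylphosphorane | C=P(c1ccccc1)(c1ccccc1)c1ccccc1 | intermediate
30 | triphenyl[2-(trimethylsilyl)ethyl]phosphonium iodide | C[Si](C)(C)CC[P+](c1ccccc1)(c1ccccc1)c1ccccc1.[I-] | intermediate
31 | triphenyl[2-(trimethylsilyl)ethylidene]phosphorane | C[Si](C)(C)CC=P(c1ccccc1)(c1ccccc1)c1ccccc1 | intermediate
32 | Z-allylsilane: 26 with (Z)-CH=CH–CH2SiMe3 on C-9 | C[Si](C)(C)C/C=C\[C@H]1CCCCN2[C@H]1[C@H](C[C@H]2[C@@H]3C[C@H](C)C(=O)O3)[C@H]4[C@@H](C)C(=O)O[C@@H]4O[C@H]5C[C@@H](C)CC[C@@H]5C(C)C | intermediate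
33 | acyl-oxocarbenium ion at C-11 | C[Si](C)(C)C/C=C\[C@H]1CCCCN2[C@H]1[C@H](C[C@H]2[C@@H]3C[C@H](C)C(=O)O3)[C@H]4[C@@H](C)C(=O)[O+]=C4 | intermediate
34 | pentacyclic amine with vinyl on C-10 (16,17-didehydro form of 35) | C=C[C@@H]1[C@H]2CCCCN3[C@H]2[C@H](C[C@H]3[C@@H]4C[C@H](C)C(=O)O4)[C@@H]5[C@H]1OC(=O)[C@@H]5C | intermediate
35 | pentacyclic tertiary amine (N-deoxy target) | CC[C@@H]1[C@H]2CCCCN3[C@H]2[C@H](C[C@H]3[C@@H]4C[C@H](C)C(=O)O4)[C@@H]5[C@H]1OC(=O)[C@@H]5C | intermediate
36 | target | CC[C@@H]1[C@H]2CCCC[N@@+]3([O-])[C@H]2[C@H](C[C@H]3[C@@H]2C[C@H](C)C(=O)O2)[C@@H]2[C@H]1OC(=O)[C@@H]2C | target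

**Step count and risks**

Total step count: 20. Longest linear sequence: 16 steps from compound 1 (steps 1, 2, 5 to 10, 12 to 15, 17 to 20).

Steps most likely to fail:

1. Step 18. Protodesilylation of the allylsilane, or proton loss from the acyl-oxocarbenium ion, may outrun C–C bond formation, and the alkene face at C-10 may be chosen poorly. Fallback (radical closure instead of cationic closure): from aldehyde 26, Wittig olefination with ethylidenetriphenylphosphorane (ethyltriphenylphosphonium bromide, KN(SiMe3)2, THF, −78 °C) gives the (Z)-propenyl compound F1. Exchange of the menthyloxy group for phenylselanyl (PhSeH, BF3·OEt2, CH2Cl2) gives the C-11 selenide F2. Bu3SnH and AIBN (slow addition, benzene, 80 °C) then generate the C-11 α-acyloxy radical, whose 6-exo cyclisation onto the Z-alkene followed by hydrogen transfer to C-16 forms ring C and the ethyl group at once and rejoins the route at amine 35.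

2. Step 5. Carbometalation of the trisubstituted, acetal-bearing butenolide may be slow, so that protodeboronation of 3 competes, and kinetic control of the protonation at C-13 may be lost. Fallback (methyl group set by hydrogenation instead of protonation): from boronate 3, the same Rh-catalysed addition to the unsubstituted butenolide (5S)-5-(menthyloxy)furan-2(5H)-one F3 (from 5-hydroxyfuran-2(5H)-one and 6 with TsOH) gives alkenyl butanolide F4. Hydrogenation (H2, Pd/C) gives the acid F5. Its dianion (LiN(iPr)2, THF, −78 °C) is treated with dimethylmethyleneiminium iodide, then MeI and NaHCO3, to give the α-methylene lactone F6. Hydrogenation from the face opposite the C-1 substituent (H2, Pd/C) sets the cis methyl group and rejoins the route at acid 9.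

3. Step 12. Steric congestion at C-9a next to the C-1 lactone may slow the addition so that the N-acyliminium ion eliminates to the enecarbamate, and a mismatched pairing of the two stereocontrol elements may erode selectivity at C-9. Fallback (substrate-controlled Mukaiyama–Mannich reaction without auxiliary): from 16, reaction with the smaller silyl ketene thioacetal F8 under BF3·OEt2 (CH2Cl2, −78 °C) gives the thioester adduct F9 after separation of the C-9 epimers; F8 is made from S-ethyl hept-6-enethioate F7 (18 and EtSH) with LiN(iPr)2 and Me3SiCl. Ozonolysis gives the C-5 aldehyde F10. CF3CO2H followed by NaBH(OAc)3 gives the ring A amine thioester F11. Fukuyama reduction (Et3SiH, Pd/C, acetone) then gives aldehyde 26, where the route is rejoined.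

Further compounds
F1 | step 18 | 26 with (Z)-prop-1-enyl on C-9 in place of CHO | C/C=C\[C@H]1CCCCN2[C@H]1[C@H](C[C@H]2[C@@H]3C[C@H](C)C(=O)O3)[C@H]4[C@@H](C)C(=O)O[C@@H]4O[C@H]5C[C@@H](C)CC[C@@H]5C(C)C
F2 | step 18 | F1 with phenylselanyl on C-11 in place of menthyloxy (both C-11 epimers) | C/C=C\[C@H]1CCCCN2[C@H]1[C@H](C[C@H]2[C@@H]3C[C@H](C)C(=O)O3)[C@H]4[C@@H](C)C(=O)OC4[Se]c5ccccc5
F3 | step 5 | (5S)-5-{[(1S,2R,5S)-5-methyl-2-(propan-2-yl)cyclohexyl]oxy}furan-2(5H)-one | O=C1C=C[C@@H](O[C@H]2C[C@@H](C)CC[C@@H]2C(C)C)O1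
F4 | step 5 | analogue of 8 without the C-13 methyl group | CC(C)(C)OC(=O)N1CC([C@H]2CC(=O)O[C@@H]2O[C@H]3C[C@@H](C)CC[C@@H]3C(C)C)=C[C@H]1C(=O)OCc1ccccc1
F5 | step 5 | analogue of 9 without the C-13 methyl group | CC(C)(C)OC(=O)N1C[C@@H]([C@H]2CC(=O)O[C@@H]2O[C@H]3C[C@@H](C)CC[C@@H]3C(C)C)C[C@H]1C(=O)O
F6 | step 5 | analogue of 9 with methylene on C-13 | CC(C)(C)OC(=O)N1C[C@@H]([C@H]2C(=C)C(=O)O[C@@H]2O[C@H]3C[C@@H](C)CC[C@@H]3C(C)C)C[C@H]1C(=O)O
F7 | step 12 | S-ethyl hept-6-enethioate | C=CCCCCC(=O)SCC
F8 | step 12 | [1-(ethylsulfanyl)hepta-1,6-dienyl]oxytrimethylsilane | C=CCCCC=C(O[Si](C)(C)C)SCC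
F9 | step 12 | analogue of 22 with S-ethyl thioester in place of the acyloxazolidinone | CC(C)(C)OC(=O)N1[C@H]([C@H](CCCC=C)C(=O)SCC)[C@@H]([C@H]2[C@@H](C)C(=O)O[C@@H]2O[C@H]3C[C@@H](C)CC[C@@H]3C(C)C)C[C@H]1[C@@H]1C[C@H](C)C(=O)O1
F10 | step 12 | analogue of 23 with S-ethyl thioester | CC(C)(C)OC(=O)N1[C@H]([C@H](CCCC=O)C(=O)SCC)[C@@H]([C@H]2[C@@H](C)C(=O)O[C@@H]2O[C@H]3C[C@@H](C)CC[C@@H]3C(C)C)C[C@H]1[C@@H]1C[C@H](C)C(=O)O1
F11 | step 12 | analogue of 25 with S-ethyl thioester on C-9 | CCSC(=O)[C@H]1CCCCN2[C@H]1[C@H](C[C@H]2[C@@H]3C[C@H](C)C(=O)O3)[C@H]4[C@@H](C)C(=O)O[C@@H]4O[C@H]5C[C@@H](C)CC[C@@H]5C(C)C
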